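**Retrosynthetic overview**

1. Target 21 is a (3S)-6,8-dimethoxy-3-methyl-tetrahydroisoquinoline bonded through C5 to C8′ of a 4′,5′-dimethoxy-2′-methylnaphthalene. End game: N-Cbz removed by H2, C4′–OMe made from C4′–Br by Pd-catalysed C–O coupling, C5′–OMe made from the C5′ naphthol.
2. Feature: naphthalene ring B′ (C5′, C6′, C7′, C8′, C4a′, C8a′) carries the isoquinoline on C8′ and oxygen on C5′, para to each other, which is the pattern of an acid-opened aryne–furan adduct. C8a′–C8′ and C4a′–C5′ are therefore disconnected to a C5-(furan-2-yl) isoquinoline and a 3-substituted 5-methylbenzyne, so the crowded C5–C8′ bond is never made between two hindered arenes.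
3. The aryne carries Br, not OMe, at the future C4′. A peri-methoxy group would assist ionisation of the C5′–O bond and take the bridge oxygen away from C5′. Bromine is large (orientation of the cycloaddition), σ-withdrawing (bridge opens at C8′–O) and is exchanged for OMe afterwards.
4. The furyl isoquinoline comes from the 5-bromide (Suzuki), which comes from N-acyliminium Pictet–Spengler closure of the Cbz-amine made by aryl Grignard opening of the L-alaninol cyclic sulfamidate (source of C3).
5. Ring order: dimethoxybenzene ring (bought) → nitrogen ring of the isoquinoline (step 3) → furan attached (step 5) → ring B′ by cycloaddition, with ring A′ arriving in the aryne (step 7).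

Key step: step 7

Assumption: the target SMILES fixes only C3 (S) and leaves the C5–C8′ axis open, so axial configuration is not controlled and rotamers about this axis are carried as a mixture.
Assumption: the (S)-N-Boc cyclic sulfamidate of L-alaninol (2) is taken as a catalogue compound.

**Route**

Step 1
Reactants: 1 1-bromo-3,5-dimethoxybenzene; 2 tert-butyl (4S)-4-methyl-1,2,3-oxathiazolidine-3-carboxylate 2,2-dioxide
Product: 5 tert-butyl N-[(2S)-1-(3,5-dimethoxyphenyl)propan-2-yl]carbamate, via aryl Grignard reagent 3 (not isolated), via N-sulfamate magnesium salt 4 (not isolated)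
Conditions: Mg, THF, 40 °C; then 2, CuI (10 mol%), THF, −20 °C to rt; then 1 M aq. HCl, rt
Reagents that add atoms: none
Why: Copper-catalysed SN2 opening of the cyclic sulfamidate by the aryl Grignard reagent takes place at the primary C–O carbon, so the nitrogen-bearing stereocentre from the chiral pool is untouched, and dilute acid hydrolyses the N-sulfamate without removing Boc.

Step 2
Reactants: 5 tert-butyl N-[(2S)-1-(3,5-dimethoxyphenyl)propan-2-yl]carbamate
Product: 7 benzyl N-[(2S)-1-(3,5-dimethoxyphenyl)propan-2-yl]carbamate, via amine hydrochloride 6 (not isolated)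
Conditions: 4 M HCl/1,4-dioxane, rt; evaporate; CbzCl, Na2CO3, THF–H2O, 0 °C to rt
Reagents that add atoms: benzyl chloroformate, O=C(Cl)OCc1ccccc1
Why: Acidolysis of the tert-butyl carbamate followed by Schotten–Baumann acylation exchanges Boc for Cbz, which survives the acids of steps 3 and 8 and leaves by hydrogenolysis at the end, without touching the stereocentre.

Step 3
Reactants: 7 benzyl N-[(2S)-1-(3,5-dimethoxyphenyl)propan-2-yl]carbamate
Product: 8 benzyl (3S)-6,8-dimethoxy-3-methyl-3,4-dihydro-1H-isoquinoline-2-carboxylate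
Conditions: (CH2O)n (1.1 equiv), TFA, CH2Cl2, 0 °C to rt
Reagents that add atoms: paraformaldehyde (as formaldehyde), C=O
Why: N-acyliminium Pictet–Spengler cyclisation, in which the iminium ion from carbamate and formaldehyde is captured by the ring position ortho to the side chain (para to one methoxy group and ortho to the other; the two ortho positions are equivalent), and the product carbamate cannot form a second iminium ion.

Step 4
Reactants: 8 benzyl (3S)-6,8-dimethoxy-3-methyl-3,4-dihydro-1H-isoquinoline-2-carboxylate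
Product: 9 benzyl (3S)-5-bromo-6,8-dimethoxy-3-methyl-3,4-dihydro-1H-isoquinoline-2-carboxylate
Conditions: NBS (1.0 equiv), MeCN, −20 to 0 °C
Reagents that add atoms: N-bromosuccinimide, O=C1CCC(=O)N1Br
Why: Electrophilic aromatic bromination should go to C5, which is para to the 8-methoxy and ortho to the 6-methoxy group, in preference to C7, which lies between two methoxy groups and has no para donor.

Step 5
Reactants: 9 benzyl (3S)-5-bromo-6,8-dimethoxy-3-methyl-3,4-dihydro-1H-isoquinoline-2-carboxylate; 10 furan-2-ylboronic acid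
Product: 11 benzyl (3S)-5-(furan-2-yl)-6,8-dimethoxy-3-methyl-3,4-dihydro-1H-isoquinoline-2-carboxylate
Conditions: Pd(OAc)2 (3 mol%), SPhos (6 mol%), K3PO4, THF–H2O, 50 °C; 10 (2.5 equiv) added in portions
Reagents that add atoms: none
Why: Suzuki–Miyaura coupling with a dialkylbiarylphosphine that accepts the electron-rich, doubly ortho-substituted bromide at a temperature low enough to compete with protodeboronation of the furylboronic acid, which is used in excess.

Step 6
Reactants: 12 2,6-dibromo-4-methylphenol
Product: 15 2-bromo-4-methyl-6-(trimethylsilyl)phenyl trifluoromethanesulfonate, via aryl trimethylsilyl ether 13 (not isolated), via lithium ortho-silylphenoxide 14 (not isolated)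
Conditions: HMDS, THF, 70 °C; concentrate; n-BuLi (1.05 equiv), THF, −78 °C; then Tf2O, −78 °C to rt
Reagents that add atoms: hexamethyldisilazane, C[Si](C)(C)N[Si](C)(C)C; trifluoromethanesulfonic anhydride, O=S(=O)(OS(=O)(=O)C(F)(F)F)C(F)(F)F
Why: O-silylation, bromine–lithium exchange at one of the two equivalent ortho bromines and anionic 1,3-shift of silicon from O to C (retro-Brook rearrangement) give the ortho-silyl phenoxide, which is triflated in the same flask, the standard preparation of ortho-silylaryl triflates.

Step 7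
Reactants: 11 benzyl (3S)-5-(furan-2-yl)-6,8-dimethoxy-3-methyl-3,4-dihydro-1H-isoquinoline-2-carboxylate; 15 2-bromo-4-methyl-6-(trimethylsilyl)phenyl trifluoromethanesulfonate
Product: 17 benzyl (3S)-5-(5-bromo-7-methyl-1,4-dihydro-1,4-epoxynaphthalen-1-yl)-6,8-dimethoxy-3-methyl-3,4-dihydro-1H-isoquinoline-2-carboxylate (bridgeheads cis through oxygen; the two diastereomers differing in the sense of the bridge relative to C3 are both expected, one is drawn), via 3-bromo-5-methylbenzyne 16 (not isolated)
Conditions: CsF (4 equiv), MeCN, rt; 15 (2 equiv) added slowly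
Reagents that add atoms: none
Why: Fluoride attacks the trimethylsilyl group of 15 and the aryl anion expels triflate from the neighbouring carbon to give aryne 16, which adds to the furan of 11 in a concerted, asynchronous [4+2] cycloaddition; this is the known aryne–furan Diels–Alder route to 1,4-epoxy-1,4-dihydronaphthalenes. Ring B′ closes by intermolecular cycloaddition, both new bonds (C8a′–C8′ and C4a′–C5′) forming in the one step across the two furan α-carbons, with the furan oxygen left as a one-atom bridge. The two new bridgehead centres (C8′ and C5′) are necessarily cis to each other through that bridge; which furan face is attacked relative to C3 is not controlled and need not be, because both centres become sp2 in step 8. The selectivity that matters is orientation: the aryl-bearing furan carbon must bond to the aryne carbon remote from bromine. Bromine lies peri to the bridgehead formed next to it and is far larger than the hydrogen on the other side, while the isoquinoline ring on the furan is held twisted by its 6-methoxy group and C4 methylene, so the transition state that places these two groups side by side should be disfavoured and the furan C–H carbon should take the hindered end. Bromine in place of the final methoxy group at the future C4′ also prepares step 8, because a σ-withdrawing peri substituent does not assist ionisation of the C5′–O bond, whereas a methoxy group there would.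

Step 8
Reactants: 17 benzyl (3S)-5-(5-bromo-7-methyl-1,4-dihydro-1,4-epoxynaphthalen-1-yl)-6,8-dimethoxy-3-methyl-3,4-dihydro-1H-isoquinoline-2-carboxylate
Product: 18 benzyl (3S)-5-(5-bromo-4-hydroxy-7-methylnaphthalen-1-yl)-6,8-dimethoxy-3-methyl-3,4-dihydro-1H-isoquinoline-2-carboxylate
Conditions: TFA (5 equiv), CH2Cl2, 0 °C to rt
Reagents that add atoms: none
Why: Acid-catalysed isomerisation of a 1,4-epoxy-1,4-dihydronaphthalene to a 1-naphthol, in which the protonated bridge ionises at C8′–O (tertiary, allylic and benzylic, and not next to the bromine-bearing ring carbon), a 1,2-hydride shift from C5′ to C6′ follows and enolisation leaves the hydroxyl on C5′, peri to bromine.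

Step 9
Reactants: 18 benzyl (3S)-5-(5-bromo-4-hydroxy-7-methylnaphthalen-1-yl)-6,8-dimethoxy-3-methyl-3,4-dihydro-1H-isoquinoline-2-carboxylate
Product: 19 benzyl (3S)-5-(5-bromo-4-methoxy-7-methylnaphthalen-1-yl)-6,8-dimethoxy-3-methyl-3,4-dihydro-1H-isoquinoline-2-carboxylate
Conditions: MeI, K2CO3, DMF, rt to 40 °C
Reagents that add atoms: iodomethane, CI
Why: Williamson ether synthesis on the naphthoxide, with no N–H left on the carbamate nitrogen to compete.

Step 10
Reactants: 19 benzyl (3S)-5-(5-bromo-4-methoxy-7-methylnaphthalen-1-yl)-6,8-dimethoxy-3-methyl-3,4-dihydro-1H-isoquinoline-2-carboxylate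
Product: 20 benzyl (3S)-5-(4,5-dimethoxy-7-methylnaphthalen-1-yl)-6,8-dimethoxy-3-methyl-3,4-dihydro-1H-isoquinoline-2-carboxylate
Conditions: Pd2(dba)3 (2.5 mol%), tBuBrettPhos (6 mol%), Cs2CO3, MeOH (5 equiv), toluene, 70 °C
Reagents that add atoms: methanol, CO
Why: Buchwald–Hartwig-type palladium-catalysed C–O coupling of an aryl bromide with methanol, in which the bulky biarylphosphine favours C–O reductive elimination over β-hydride elimination from the palladium methoxide and the carbonate base spares the N,N-disubstituted carbamate.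

Step 11
Reactants: 20 benzyl (3S)-5-(4,5-dimethoxy-7-methylnaphthalen-1-yl)-6,8-dimethoxy-3-methyl-3,4-dihydro-1H-isoquinoline-2-carboxylate
Product: 21 (3S)-5-(4,5-dimethoxy-7-methylnaphthalen-1-yl)-6,8-dimethoxy-3-methyl-1,2,3,4-tetrahydroisoquinoline
Conditions: H2 (1 atm), 10% Pd/C, EtOAc–EtOH, rt
Reagents that add atoms: none
Why: Hydrogenolysis of the benzyl carbamate and loss of CO2 free the secondary amine, while the aryl methyl ethers, the naphthalene and the C3 stereocentre are not affected.

**Compound list**

1 | 1-bromo-3,5-dimethoxybenzene | COc1cc(Br)cc(OC)c1 | starting material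
2 | tert-butyl (4S)-4-methyl-1,2,3-oxathiazolidine-3-carboxylate 2,2-dioxide | C[C@H]1COS(=O)(=O)N1C(=O)OC(C)(C)C | starting material
3 | (3,5-dimethoxyphenyl)magnesium bromide | COc1cc([Mg]Br)cc(OC)c1 | intermediate (not isolated)
4 | bromomagnesium N-(tert-butoxycarbonyl)-N-[(2S)-1-(3,5-dimethoxyphenyl)propan-2-yl]sulfamate | C[C@H](N(C(=O)OC(C)(C)C)S(=O)(=O)[O-])Cc1cc(OC)cc(OC)c1.[Mg+]Br | intermediate (not isolated)
5 | tert-butyl N-[(2S)-1-(3,5-dimethoxyphenyl)propan-2-yl]carbamate | C[C@H](NC(=O)OC(C)(C)C)Cc1cc(OC)cc(OC)c1 | intermediate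
6 | (2S)-1-(3,5-dimethoxyphenyl)propan-2-aminium chloride | C[C@H]([NH3+])Cc1cc(OC)cc(OC)c1.[Cl-] | intermediate (not isolated)
7 | benzyl N-[(2S)-1-(3,5-dimethoxyphenyl)propan-2-yl]carbamate | C[C@H](NC(=O)OCc1ccccc1)Cc1cc(OC)cc(OC)c1 | intermediate
8 | benzyl (3S)-6,8-dimethoxy-3-methyl-3,4-dihydro-1H-isoquinoline-2-carboxylate | COc1cc(OC)cc2c1CN(C(=O)OCc1ccccc1)[C@@H](C)C2 | intermediate
9 | benzyl (3S)-5-bromo-6,8-dimethoxy-3-methyl-3,4-dihydro-1H-isoquinoline-2-carboxylate | COc1cc(OC)c(Br)c2c1CN(C(=O)OCc1ccccc1)[C@@H](C)C2 | intermediate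
10 | furan-2-ylboronic acid | OB(O)c1ccco1 | starting material
11 | benzyl (3S)-5-(furan-2-yl)-6,8-dimethoxy-3-methyl-3,4-dihydro-1H-isoquinoline-2-carboxylate | COc1cc(OC)c(-c2ccco2)c2c1CN(C(=O)OCc1ccccc1)[C@@H](C)C2 | intermediate
12 | 2,6-dibromo-4-methylphenol | Cc1cc(Br)c(O)c(Br)c1 | starting material
13 | (2,6-dibromo-4-methylphenoxy)trimethylsilane | Cc1cc(Br)c(O[Si](C)(C)C)c(Br)c1 | intermediate (not isolated)
14 | lithium 2-bromo-4-methyl-6-(trimethylsilyl)phenolate | Cc1cc(Br)c([O-])c([Si](C)(C)C)c1.[Li+] | intermediate (not isolated)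
15 | 2-bromo-4-methyl-6-(trimethylsilyl)phenyl trifluoromethanesulfonate | Cc1cc(Br)c(OS(=O)(=O)C(F)(F)F)c([Si](C)(C)C)c1 | intermediate
16 | 3-bromo-5-methylbenzyne | CC1=CC#CC(Br)=C1 | intermediate (not isolated)
17 | benzyl (3S)-5-(5-bromo-7-methyl-1,4-dihydro-1,4-epoxynaphthalen-1-yl)-6,8-dimethoxy-3-methyl-3,4-dihydro-1H-isoquinoline-2-carboxylate (one bridge diastereomer drawn) | COc1cc(OC)c([C@@]3(O4)C=C[C@H]4c4c(Br)cc(C)cc43)c2c1CN(C(=O)OCc1ccccc1)[C@@H](C)C2 | intermediate
18 | benzyl (3S)-5-(5-bromo-4-hydroxy-7-methylnaphthalen-1-yl)-6,8-dimethoxy-3-methyl-3,4-dihydro-1H-isoquinoline-2-carboxylate | COc1cc(OC)c(-c2ccc(O)c3c(Br)cc(C)cc23)c2c1CN(C(=O)OCc1ccccc1)[C@@H](C)C2 | intermediate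
19 | benzyl (3S)-5-(5-bromo-4-methoxy-7-methylnaphthalen-1-yl)-6,8-dimethoxy-3-methyl-3,4-dihydro-1H-isoquinoline-2-carboxylate | COc1cc(OC)c(-c2ccc(OC)c3c(Br)cc(C)cc23)c2c1CN(C(=O)OCc1ccccc1)[C@@H](C)C2 | intermediate
20 | benzyl (3S)-5-(4,5-dimethoxy-7-methylnaphthalen-1-yl)-6,8-dimethoxy-3-methyl-3,4-dihydro-1H-isoquinoline-2-carboxylate | COc1cc(OC)c(-c2ccc(OC)c3c(OC)cc(C)cc23)c2c1CN(C(=O)OCc1ccccc1)[C@@H](C)C2 | intermediate
21 | (3S)-5-(4,5-dimethoxy-7-methylnaphthalen-1-yl)-6,8-dimethoxy-3-methyl-1,2,3,4-tetrahydroisoquinoline | COc1cc(OC)c(-c2ccc(OC)c3c(OC)cc(C)cc23)c2c1CN[C@@H](C)C2 | target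

**Step count**

Total: 11 steps. Longest linear sequence: 10 steps (steps 1–5 and 7–11); the aryne branch is step 6.

**Steps most likely to fail**

Step 7 (key step). The aryne may add across the furan in the reverse orientation, or unselectively. The furan C–H terminus is the more nucleophilic end and the aryne carbon remote from bromine the more electrophilic one, so the electronic preference works against the steric one on which the step relies. Fallback (ring B′ is built before the biaryl bond, not on it), setting out from 15 and 9: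
- The same aryne is trapped with furan itself (CsF, MeCN), where no orientation question exists, to give 5-bromo-7-methyl-1,4-dihydro-1,4-epoxynaphthalene F1.
- Acid opening (TFA, CH2Cl2) should give 8-bromo-6-methylnaphthalen-1-ol F2, with the hydroxyl peri to bromine.
- MeI, K2CO3 gives 1-bromo-8-methoxy-3-methylnaphthalene F3.
- NaOMe, CuI, DMF–MeOH, 110 °C gives 1,8-dimethoxy-3-methylnaphthalene F4.
- NBS in MeCN should brominate para to the methoxy group of the methyl-free ring to give 1-bromo-4,5-dimethoxy-7-methylnaphthalene F5.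
- n-BuLi, then B(OiPr)3 and aqueous acid give (4,5-dimethoxy-7-methylnaphthalen-1-yl)boronic acid F6.
- Suzuki–Miyaura coupling of F6 with bromide 9 (Pd(OAc)2, SPhos, K3PO4, toluene–H2O, 100 °C) forms the C5–C8′ bond directly and comes back to the route at 20.

Step 10. At the crowded peri position, C–O reductive elimination may be slow, so that β-hydride elimination from the palladium methoxide takes over and bromine is lost without ether formation. Fallback (oxygen brought in through boron, which has no such pathway), setting out from 19: Miyaura borylation (B2pin2, Pd(dppf)Cl2, KOAc, 1,4-dioxane, 90 °C) gives the C4′ pinacol boronate F7. NaBO3·4H2O in THF–H2O oxidises it to the C4′ naphthol F8. MeI, K2CO3, DMF then gives 20.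

Step 5. Protodeboronation of furan-2-ylboronic acid under aqueous base may outpace oxidative addition into the hindered, electron-rich bromide. Fallback (polarity reversed, boron on the stable partner), setting out from 9: Miyaura borylation (B2pin2, Pd(OAc)2, XPhos, KOAc, 1,4-dioxane, 90 °C) gives the isoquinoline C5 pinacol boronate F9. Coupling of F9 with 2-bromofuran (Pd(OAc)2, SPhos, K3PO4, 1,4-dioxane–H2O, 60 °C) comes back to the route at 11.

**Further compounds**

F1 | step 7 | 5-bromo-7-methyl-1,4-dihydro-1,4-epoxynaphthalene (racemic) | Cc1cc(Br)c2c(c1)C1C=CC2O1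
F2 | step 7 | 8-bromo-6-methylnaphthalen-1-ol | Cc1cc(Br)c2c(O)cccc2c1
F3 | step 7 | 1-bromo-8-methoxy-3-methylnaphthalene | Cc1cc(Br)c2c(OC)cccc2c1
F4 | step 7 | 1,8-dimethoxy-3-methylnaphthalene | Cc1cc(OC)c2c(OC)cccc2c1
F5 | step 7 | 1-bromo-4,5-dimethoxy-7-methylnaphthalene | Cc1cc(OC)c2c(OC)ccc(Br)c2c1
F6 | step 7 | (4,5-dimethoxy-7-methylnaphthalen-1-yl)boronic acid | Cc1cc(OC)c2c(OC)ccc(B(O)O)c2c1
F7 | step 10 | benzyl (3S)-6,8-dimethoxy-5-[4-methoxy-7-methyl-5-(4,4,5,5-tetramethyl-1,3,2-dioxaborolan-2-yl)naphthalen-1-yl]-3-methyl-3,4-dihydro-1H-isoquinoline-2-carboxylate | COc1cc(OC)c(-c2ccc(OC)c3c(B4OC(C)(C)C(C)(C)O4)cc(C)cc23)c2c1CN(C(=O)OCc1ccccc1)[C@@H](C)C2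
F8 | step 10 | benzyl (3S)-5-(5-hydroxy-4-methoxy-7-methylnaphthalen-1-yl)-6,8-dimethoxy-3-methyl-3,4-dihydro-1H-isoquinoline-2-carboxylate | COc1cc(OC)c(-c2ccc(OC)c3c(O)cc(C)cc23)c2c1CN(C(=O)OCc1ccccc1)[C@@H](C)C2
F9 | step 5 | benzyl (3S)-6,8-dimethoxy-3-methyl-5-(4,4,5,5-tetramethyl-1,3,2-dioxaborolan-2-yl)-3,4-dihydro-1H-isoquinoline-2-carboxylate | COc1cc(OC)c(B3OC(C)(C)C(C)(C)O3)c2c1CN(C(=O)OCc1ccccc1)[C@@H](C)C2
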